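**Assumption:** guaiane numbering is used for both halves (C1–C5 five-membered ring; C1 and C5–C10 seven-membered ring; lactone O on C6, C12 = lactone C=O, C13 on C11, C14 on C10, C15 on C4). Unprimed atoms belong to the alkene half (unit A), primed atoms to the ketone half (unit B); α is the face of H-1 in the monomers. In this numbering the target is 1R,2S,3R,6S,7S,10S,11S,1'R,2'R,4'S,5'R,6'S,7'S,10'S,11'S.

## Retrosynthetic overview

1. Target 19 ⇐ bis-silyl ether 18 ⇐ C3 carboxylic acid 15 by radical decarboxylation; the carboxyl is a traceless activating group.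
2. 15 ⇐ benzyl ester 14 ⇐ intermolecular Mukaiyama–Michael addition (C2–C2') followed by intramolecular Michael closure (C3–C5') between silyl dienol ether 11 (unit B) and dienoate 9 (unit A).
3. 9 (through dienyl triflate 8 and carbonylation) and 11 both ⇐ enone 6 ⇐ 10-epi-isophotosantonic lactone 5.
4. 5 ⇐ isophotosantonic lactone 2 by inversion of the C10 carbinol (dehydration, bromohydrin, tin hydride) ⇐ α-santonin 1 by photorearrangement.
5. Ring order: lactone and carbocycles come from santonin; 6/6 → 5/7 in step 1; the bicyclo[2.2.1]heptanone is closed last, in step 9.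

## Route

Step 1
Reactants: 1 (−)-α-santonin
Product: 2 isophotosantonic lactone (10α-hydroxy-3-oxo-1αH-guai-4-en-6α,12-olide; 10R)
Conditions: hν (Hg lamp, Pyrex), AcOH–H2O (1:1), reflux
Reagents that add atoms: water, O
Why: Acid-mediated photorearrangement of the cross-conjugated cyclohexadienone (santonin → isophotosantonic lactone), in which C1–C5 bonding and opening of the cyclopropyl cation by water at C10 from the side opposite the departing C5 bond give the 5/7 skeleton with 1α-H (1R) and 10α-OH (10R), while C6, C7 and C11 are untouched.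

Step 2
Reactants: 2 isophotosantonic lactone
Product: 3 3-oxo-1αH-guaia-4,9-dien-6α,12-olide
Conditions: SOCl2, pyridine, CH2Cl2, −20 → 0 °C
Reagents that add atoms: none
Why: Dehydration through the chlorosulfite by base-induced anti elimination (E2), where H-1 is cis to the leaving group so the conjugated 1(10)-alkene cannot form and loss of H-9β gives the trisubstituted 9,10-alkene (any exocyclic 10(14)-isomer formed alongside converges on 5 in steps 3 and 4).

Step 3
Reactants: 3 3-oxo-1αH-guaia-4,9-dien-6α,12-olide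
Product: 4 9α-bromo-10β-hydroxy-3-oxo-1αH-guai-4-en-6α,12-olide
Conditions: NBS, acetone–H2O (4:1), 0 °C
Reagents that add atoms: N-bromosuccinimide, O=C1CCC(=O)N1Br; water, O
Why: Bromohydrin formation, in which the bromonium ion forms on the α face (the side of H-1, whereas the β side of C10 is flanked by C2) and water opens it anti at the tertiary carbon (Markovnikov), placing the new C10–O bond on the β face (10R) and bromine at C9α; the electron-poor tetrasubstituted enone alkene does not react.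

Step 4
Reactants: 4 9α-bromo-10β-hydroxy-3-oxo-1αH-guai-4-en-6α,12-olide
Product: 5 10-epi-isophotosantonic lactone (10β-hydroxy-3-oxo-1αH-guai-4-en-6α,12-olide; 10S)
Conditions: Bu3SnH, AIBN (cat.), PhH, 80 °C
Reagents that add atoms: none
Why: Radical chain dehalogenation removes the C9 bromine without touching the C10 carbinol, so the net result of steps 2–4 is inversion at C10 (10β-OH, 10α-Me).

Step 5
Reactants: 5 10-epi-isophotosantonic lactone
Product: 6 10β-(triethylsilyloxy)-3-oxo-1αH-guai-4-en-6α,12-olide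
Conditions: Et3SiOTf, 2,6-lutidine, CH2Cl2, −78 → 0 °C
Reagents that add atoms: triethylsilyl trifluoromethanesulfonate, CC[Si](CC)(CC)OS(=O)(=O)C(F)(F)F
Why: Silylation of the hindered tertiary alcohol with a silyl triflate and a non-nucleophilic base at low temperature leaves enone and lactone alone; no stereocentre is formed.

Step 6
Reactants: 6 10β-(triethylsilyloxy)-3-oxo-1αH-guai-4-en-6α,12-olide
Product: 8 3-(trifluoromethanesulfonyloxy)-10β-(triethylsilyloxy)-1αH-guaia-2,4-dien-6α,12-olide, via potassium dienolate 7 (not isolated)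
Conditions: KN(SiMe3)2 (1.05 equiv), THF, −78 °C; then PhNTf2, −78 → 0 °C
Reagents that add atoms: N-phenylbis(trifluoromethanesulfonimide), O=S(=O)(N(c1ccccc1)S(=O)(=O)C(F)(F)F)C(F)(F)F
Why: Enol triflate formation: kinetic deprotonation at the α'-CH2 (C2; the ketone is several pKa units more acidic than the lactone α-CH) by the hindered potassium amide gives the cross-conjugated potassium dienolate, which is O-triflated; no stereocentre is formed and C1 stays sp3.

Step 7
Reactants: 8 3-(trifluoromethanesulfonyloxy)-10β-(triethylsilyloxy)-1αH-guaia-2,4-dien-6α,12-olide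
Product: 9 benzyl 10β-(triethylsilyloxy)-1αH-guaia-2,4-dien-6α,12-olide-3-carboxylate
Conditions: Pd(OAc)2 (5 mol %), 1,3-bis(diphenylphosphino)propane (5 mol %), CO (1 atm), BnOH, Et3N, DMF, 25 °C
Reagents that add atoms: carbon monoxide, [C-]#[O+]; benzyl alcohol, OCc1ccccc1
Why: Palladium-catalysed alkoxycarbonylation of the alkenyl triflate (oxidative addition, CO insertion, alcoholysis) runs at room temperature and puts an electron-withdrawing ester on C3, which makes C2 a Michael acceptor position; no stereocentre is formed.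

Step 8
Reactants: 6 10β-(triethylsilyloxy)-3-oxo-1αH-guai-4-en-6α,12-olide
Product: 11 3-(trimethylsilyloxy)-10β-(triethylsilyloxy)-1αH-guaia-2,4-dien-6α,12-olide, via lithium dienolate 10 (not isolated)
Conditions: LiN(i-Pr)2 (1.05 equiv), THF, −78 °C; then Me3SiCl, −78 → 0 °C; non-aqueous work-up, used at once
Reagents that add atoms: chlorotrimethylsilane, C[Si](C)(C)Cl
Why: Kinetic enolisation at C2 with the lithium amide and O-silylation of the lithium dienolate give the 3-silyloxy-2,4-diene (silyl dienol ether formation), the neutral Michael donor for the coupling; no stereocentre is formed.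

Step 9
Reactants: 11 3-(trimethylsilyloxy)-10β-(triethylsilyloxy)-1αH-guaia-2,4-dien-6α,12-olide and 9 benzyl 10β-(triethylsilyloxy)-1αH-guaia-2,4-dien-6α,12-olide-3-carboxylate
Product: 14 3-exo-benzyloxycarbonyl-10,10'-bis-O-triethylsilyl derivative of the target (3'-ketone; 4'-endo-methyl), via ketene acetal Michael adduct 12 (not isolated), via bridged silyl enol ether 13 (not isolated)
Conditions: HN(SO2CF3)2 (5 mol %, gives Me3SiN(SO2CF3)2 in the flask), CH2Cl2, −78 → −40 °C; then aq. citric acid, THF, 0 °C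
Reagents that add atoms: none
Why: The silyl Lewis acid activates the unsaturated ester of 9 so that the nucleophilic C2' terminus of 11 adds to C2 (intermolecular Mukaiyama–Michael reaction) and the resulting silyl ketene acetal closes onto C5' of the silyl-activated enone (intramolecular Michael reaction; overall a double Michael annulation), each partner reacting on its α face anti to the C10/C10' carbon next to the reacting centre, which fixes C2 (S), C2' (R), C5' (R) and the endo fusion at C3, while ketonisation puts hydrogen exo at C4' (S) because the endo face is covered by the unit A ring and the exo site under the 10'-oxygen cannot hold a methyl group.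

Step 10
Reactants: 14 3-exo-benzyloxycarbonyl-10,10'-bis-O-triethylsilyl derivative of the target
Product: 15 3-exo-carboxy-10,10'-bis-O-triethylsilyl derivative of the target
Conditions: H2 (1 atm), Pd/C (10 wt %), EtOAc, 25 °C
Reagents that add atoms: none
Why: Hydrogenolysis of the benzyl ester under neutral conditions, to which the tetrasubstituted 4,5-alkene, the ketone, the lactones and the silyl ethers are inert; no stereocentre is touched.

Step 11
Reactants: 15 3-exo-carboxy-10,10'-bis-O-triethylsilyl derivative of the target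
Product: 18 10,10'-bis-O-triethylsilyl ether of the target, via acid chloride 16 (not isolated), via Barton ester 17 (not isolated)
Conditions: 1-chloro-N,N,2-trimethylpropenylamine, CH2Cl2, 0 °C; then sodium 2-mercaptopyridine N-oxide (C5H4NOSNa), DMAP (cat.), t-BuSH, PhH, hν (tungsten lamp), 25 °C
Reagents that add atoms: none
Why: Barton radical decarboxylation, in which the thiohydroxamate ester fragments to the C3 allyl radical that takes hydrogen from t-BuSH on the open exo face of C3 (cis ring fusion, 3R), and reversible thiyl-mediated allylic hydrogen transfer returns any 3-ene isomer to the more stable tetrasubstituted 4,5-alkene.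

Step 12
Reactants: 18 10,10'-bis-O-triethylsilyl ether of the target
Product: 19 CNP0243924.4 (target)
Conditions: HF·pyridine, pyridine, THF, 0 → 25 °C
Reagents that add atoms: none
Why: Buffered fluoride cleavage (desilylation) of the two tertiary triethylsilyl ethers does not epimerise C4', open the lactones or ionise the allylic C6–O bond; no stereocentre is formed.

## Compound list

1 | (−)-α-santonin, (3S,3aS,5aS,9bS)-3,5a,9-trimethyl-3a,4,5,9b-tetrahydronaphtho[1,2-b]furan-2,8(3H,5aH)-dione | CC1=C2[C@H]3OC(=O)[C@@H](C)[C@@H]3CC[C@@]2(C)C=CC1=O | starting material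
2 | isophotosantonic lactone, 10α-hydroxy-3-oxo-1αH-guai-4-en-6α,12-olide (1R,6S,7S,10R,11S) | CC1=C2[C@H]3OC(=O)[C@@H](C)[C@@H]3CC[C@@](C)(O)[C@@H]2CC1=O | intermediate
3 | 3-oxo-1αH-guaia-4,9-dien-6α,12-olide | CC1=C2[C@H]3OC(=O)[C@@H](C)[C@@H]3CC=C(C)[C@@H]2CC1=O | intermediate
4 | 9α-bromo-10β-hydroxy-3-oxo-1αH-guai-4-en-6α,12-olide | CC1=C2[C@H]3OC(=O)[C@@H](C)[C@@H]3C[C@@H](Br)[C@](C)(O)[C@@H]2CC1=O | intermediate
5 | 10-epi-isophotosantonic lactone, 10β-hydroxy-3-oxo-1αH-guai-4-en-6α,12-olide (1R,6S,7S,10S,11S) | CC1=C2[C@H]3OC(=O)[C@@H](C)[C@@H]3CC[C@](C)(O)[C@@H]2CC1=O | intermediate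
6 | 10β-(triethylsilyloxy)-3-oxo-1αH-guai-4-en-6α,12-olide | CC1=C2[C@H]3OC(=O)[C@@H](C)[C@@H]3CC[C@](C)(O[Si](CC)(CC)CC)[C@@H]2CC1=O | intermediate
7 | potassium cross-conjugated dienolate of 6 (C2=C3(OK)–C4=C5) | CC1=C2[C@H]3OC(=O)[C@@H](C)[C@@H]3CC[C@](C)(O[Si](CC)(CC)CC)[C@@H]2C=C1O[K] | intermediate
8 | 3-(trifluoromethanesulfonyloxy)-10β-(triethylsilyloxy)-1αH-guaia-2,4-dien-6α,12-olide | CC1=C2[C@H]3OC(=O)[C@@H](C)[C@@H]3CC[C@](C)(O[Si](CC)(CC)CC)[C@@H]2C=C1OS(=O)(=O)C(F)(F)F | intermediate
9 | benzyl 10β-(triethylsilyloxy)-1αH-guaia-2,4-dien-6α,12-olide-3-carboxylate | CC1=C2[C@H]3OC(=O)[C@@H](C)[C@@H]3CC[C@](C)(O[Si](CC)(CC)CC)[C@@H]2C=C1C(=O)OCc1ccccc1 | intermediate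
10 | lithium cross-conjugated dienolate of 6 (C2=C3(OLi)–C4=C5) | CC1=C2[C@H]3OC(=O)[C@@H](C)[C@@H]3CC[C@](C)(O[Si](CC)(CC)CC)[C@@H]2C=C1O[Li] | intermediate
11 | 3-(trimethylsilyloxy)-10β-(triethylsilyloxy)-1αH-guaia-2,4-dien-6α,12-olide | CC1=C2[C@H]3OC(=O)[C@@H](C)[C@@H]3CC[C@](C)(O[Si](CC)(CC)CC)[C@@H]2C=C1O[Si](C)(C)C | intermediate
12 | C2–C2' Michael adduct: unit A as benzyl trimethylsilyl ketene acetal at C3 (C4=C5 kept), unit B as 3'-oxo-4'-ene; both new bonds on the α faces | CC1=C2[C@H]3OC(=O)[C@@H](C)[C@@H]3CC[C@](C)(O[Si](CC)(CC)CC)[C@@H]2[C@@H]([C@H]4C(=O)C(C)=C5[C@H]6OC(=O)[C@@H](C)[C@@H]6CC[C@](C)(O[Si](CC)(CC)CC)[C@H]45)C1=C(O[Si](C)(C)C)OCc1ccccc1 | intermediate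
13 | bridged adduct (C2–C2' and C3–C5' bonds) as 3'-trimethylsilyl enol ether (C3'=C4'), 3-exo-CO2Bn, 10β,10'β-bis(triethylsilyloxy) | CC1=C2[C@H]3OC(=O)[C@@H](C)[C@@H]3CC[C@](C)(O[Si](CC)(CC)CC)[C@@H]2[C@H]2[C@H]3C(O[Si](C)(C)C)=C(C)[C@]4([C@@H]3[C@@](C)(O[Si](CC)(CC)CC)CC[C@H]3[C@H](C)C(=O)O[C@@H]34)[C@@]12C(=O)OCc1ccccc1 | intermediate
14 | 3-exo-benzyloxycarbonyl-10,10'-bis-O-triethylsilyl derivative of the target (3'-ketone, 4'-endo-methyl, unit A ring endo) | CC1=C2[C@H]3OC(=O)[C@@H](C)[C@@H]3CC[C@](C)(O[Si](CC)(CC)CC)[C@@H]2[C@H]2[C@H]3C(=O)[C@@H](C)[C@]4([C@@H]3[C@@](C)(O[Si](CC)(CC)CC)CC[C@H]3[C@H](C)C(=O)O[C@@H]34)[C@@]12C(=O)OCc1ccccc1 | intermediate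
15 | 3-exo-carboxy-10,10'-bis-O-triethylsilyl derivative of the target | CC1=C2[C@H]3OC(=O)[C@@H](C)[C@@H]3CC[C@](C)(O[Si](CC)(CC)CC)[C@@H]2[C@H]2[C@H]3C(=O)[C@@H](C)[C@]4([C@@H]3[C@@](C)(O[Si](CC)(CC)CC)CC[C@H]3[C@H](C)C(=O)O[C@@H]34)[C@@]12C(=O)O | intermediate
16 | acid chloride of 15 | CC1=C2[C@H]3OC(=O)[C@@H](C)[C@@H]3CC[C@](C)(O[Si](CC)(CC)CC)[C@@H]2[C@H]2[C@H]3C(=O)[C@@H](C)[C@]4([C@@H]3[C@@](C)(O[Si](CC)(CC)CC)CC[C@H]3[C@H](C)C(=O)O[C@@H]34)[C@@]12C(=O)Cl | intermediate
17 | Barton ester of 15 (O-acyl N-hydroxypyridine-2-thione) | CC1=C2[C@H]3OC(=O)[C@@H](C)[C@@H]3CC[C@](C)(O[Si](CC)(CC)CC)[C@@H]2[C@H]2[C@H]3C(=O)[C@@H](C)[C@]4([C@@H]3[C@@](C)(O[Si](CC)(CC)CC)CC[C@H]3[C@H](C)C(=O)O[C@@H]34)[C@@]12C(=O)ON1C=CC=CC1=S | intermediate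
18 | 10,10'-bis-O-triethylsilyl ether of the target | CC1=C2[C@H]3OC(=O)[C@@H](C)[C@@H]3CC[C@](C)(O[Si](CC)(CC)CC)[C@@H]2[C@H]2[C@H]3C(=O)[C@@H](C)[C@]4([C@@H]3[C@@](C)(O[Si](CC)(CC)CC)CC[C@H]3[C@H](C)C(=O)O[C@@H]34)[C@@H]12 | intermediate
19 | CNP0243924.4 (1R,2S,3R,6S,7S,10S,11S,1'R,2'R,4'S,5'R,6'S,7'S,10'S,11'S in guaiane numbering) | CC1=C2[C@H]3OC(=O)[C@@H](C)[C@@H]3CC[C@](C)(O)[C@@H]2[C@H]2[C@H]3C(=O)[C@@H](C)[C@]4([C@@H]3[C@@](C)(O)CC[C@H]3[C@H](C)C(=O)O[C@@H]34)[C@@H]12 | target

## Step count and risks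

Total: 12 steps from α-santonin. Longest linear sequence: 11 steps (steps 1–7 and 9–12; step 8 is a one-step branch from 6).

**Risk at step 9 (double Michael annulation).** The dienes 8, 9 and 11 are 5H-cyclopentadienes that can undergo [1,5]-hydrogen shifts or dimerise on standing, so they must be kept cold and used at once. The allylic lactone C–O bonds are also sensitive to the Lewis acid, and the second bond joins a quaternary C3 to a quaternary C5'. The fallback gives up the ester activating group. It sets out from triflate 8, which is reduced (Pd(OAc)2, PPh3, Bu3N, HCO2H, DMF, 40 °C) to the parent diene 10β-(triethylsilyloxy)-1αH-guaia-2,4-dien-6α,12-olide F1. F1 and an excess of silyl dienol ether 11 are then joined without catalyst in a thermal [4+2] cycloaddition (neat or 2 M in toluene, 25–40 °C, several days) to the bridged 3'-trimethylsilyl enol ether F2, which already carries hydrogen at C3. Mild acid hydrolysis of F2 gives the bis-silyl ether directly, so steps 10 and 11 fall away; the fallback comes back to the route at 18.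

**Risk at step 11 (radical decarboxylation).** The C3 radical is allylic, so hydrogen could be delivered to C5 instead and leave the 3-ene isomer. The fallback replaces the free-radical step by a metal-mediated one that exchanges the C3 substituent on the same carbon. It sets out from acid 15: its chloride 16 is reduced with Bu3SnH and Pd(PPh3)4 (PhH, 25 °C) to the C3 aldehyde of the bis-silyl ether F3, and F3 is decarbonylated with one equivalent of RhCl(PPh3)3 (PhCN, 130 °C, Tsuji–Wilkinson decarbonylation, retention at C3). It comes back to the route at 18.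

**Risk at step 3 (C10 inversion).** The facial preference of the 9,10-alkene is an estimate. If bromine enters from the β face, steps 3 and 4 simply return 2. The fallback uses the opposite stereochemical logic, in which oxygen itself enters on the more accessible face. It sets out from alkene 3: Mukaiyama hydration (Co(acac)2, PhSiH3, O2, THF, 25 °C) gives the tertiary hydroperoxide 10β-hydroperoxy-3-oxo-1αH-guai-4-en-6α,12-olide F4, which is reduced with PPh3 to the alcohol. It comes back to the route at 5 and replaces steps 3 and 4.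

Further compounds
F1 | step 9 | 10β-(triethylsilyloxy)-1αH-guaia-2,4-dien-6α,12-olide | CC1=C2[C@H]3OC(=O)[C@@H](C)[C@@H]3CC[C@](C)(O[Si](CC)(CC)CC)[C@@H]2C=C1
F2 | step 9 | bridged adduct as 3'-trimethylsilyl enol ether with hydrogen at C3 and 10β,10'β-bis(triethylsilyloxy) | CC1=C2[C@H]3OC(=O)[C@@H](C)[C@@H]3CC[C@](C)(O[Si](CC)(CC)CC)[C@@H]2[C@H]2[C@H]3C(O[Si](C)(C)C)=C(C)[C@]4([C@@H]3[C@@](C)(O[Si](CC)(CC)CC)CC[C@H]3[C@H](C)C(=O)O[C@@H]34)[C@@H]12
F3 | step 11 | 3-exo-formyl-10,10'-bis-O-triethylsilyl derivative of the target | CC1=C2[C@H]3OC(=O)[C@@H](C)[C@@H]3CC[C@](C)(O[Si](CC)(CC)CC)[C@@H]2[C@H]2[C@H]3C(=O)[C@@H](C)[C@]4([C@@H]3[C@@](C)(O[Si](CC)(CC)CC)CC[C@H]3[C@H](C)C(=O)O[C@@H]34)[C@@]12C=O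
F4 | step 3 | 10β-hydroperoxy-3-oxo-1αH-guai-4-en-6α,12-olide | CC1=C2[C@H]3OC(=O)[C@@H](C)[C@@H]3CC[C@](C)(OO)[C@@H]2CC1=O
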